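## Analysis of the target

Target 13 is a 2,5-diaryl-3,4-dimethyltetrahydrofuran: one oxolane ring (O1, C2, C3, C4, C5), four contiguous stereocentres and two 4-hydroxy-3,5-dimethoxyphenyl groups. The ring is numbered so that C2 carries the aryl group that is trans to its neighbouring methyl group, and the descriptors are then 2S,3S,4S,5R. The two aryl groups are cis to each other, the two methyl groups are trans, the C2 aryl is trans to the C3 methyl and the C5 aryl is cis to the C4 methyl. The constitution is symmetric but the configuration is not, so the two halves cannot be made by one doubled operation. Both ring C–O bonds are benzylic and flanked by electron-rich arenes: acids can ionise them and epimerise C2 or C5, hydrogenation catalysts can cleave them, and the phenols are acidic and easily oxidised. The hard part is the cis pair C4 methyl/C5 aryl, which any equilibration at C5 would turn into the more stable trans arrangement, whereas C2 and C3 already sit in their preferred arrangement. The route therefore rests on the bonds C4–C5 and O1–C2, which together define the cis-4-methyl-5-aryl-γ-butyrolactone 5, in which C2 is still a carbonyl carbon: the difficult pair is made first under catalyst control, and the carbonyl group remains as the handle for C3 and C2.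

## Retrosynthetic reasoning

13 to 12. Only the phenol on the C5 aryl is masked, as a benzyl ether, and the O–CH2Ph bond is cut last. The mask keeps that oxygen non-acidic through the enolate and hydride steps. Because the benzyloxy group is forced out of the arene plane by its two methoxy neighbours, it also makes the C5 aryl a poorer cation-stabilising group than a free 4-hydroxyaryl, which protects C5 in the Lewis acid step. The phenol on the C2 aryl is never protected.

12 to 9 and 10. The C2–aryl bond is cut. C2 is next to O1, so it can be an oxocarbenium carbon (ion 11, from acetate 9), and phenol 10 is a nucleophile at the position para to its hydroxyl because both ortho positions are occupied. This bond is chosen because C2 is the centre whose required arrangement, trans to the C3 methyl, is the stable one. The forward reaction must deliver the arene to that face and must not ionise C5. The 4-hydroxyaryl group makes the C2–O1 bond reversible under the same Lewis acid, so an error at C2 can correct itself.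

9 to 7. The acetal carbon is taken back to the lactone carbonyl. One hydride equivalent and an acyl trap (through aluminium hemiacetal 8) are enough. What is gained is a lactone whose carbonyl group can serve first as an enolate and then as the acetal.

7 to 5. The C3–CH3 bond is cut. In enolate 6 the C4 methyl and the C5 aryl lie on the same face, so a methyl electrophile has one open face, and that face gives the required 3,4-trans arrangement.

5 to 3 and 4. The bonds C4–C5 and O1–C2 are cut together. This is a polarity-reversed union: under a chiral carbene catalyst the β-carbon of enal 4 acts as a nucleophile towards the carbonyl carbon of aldehyde 3, and the former formyl carbon of 4 ends as the lactone carbonyl. The cut is made here because it produces both centres of the difficult pair and the ring in one catalytic step from two aldehydes. The forward reaction must fix the absolute configuration (4S,5R), favour the cis lactone, and favour cross-reaction over self-reaction of 4.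

3 to 1 and 2. The aryl ether bond is cut; 3 is the benzyl ether of commercial aldehyde 1.

## Alternatives that were turned down

Alternative 1: The two C–CH3 bonds are cut. An enantiopure (S)-5-arylbutenolide A1 would take up a methyl group from Me2CuLi at its β-carbon anti to the aryl group, and the enolate would be methylated in the same flask with iodomethane anti to the new methyl group, giving the all-trans lactone A2.
- For: both methyl groups are set in one operation by well-understood substrate control. The second aryl group can then be attached at the carbonyl carbon of A2 by addition of an aryl nucleophile followed by ionic reduction with Et3SiH and BF3·OEt2. Hydride enters anti to the α-methyl group, which leaves the new aryl cis to it; this is the C4/C5 relationship of 13, and the aryl of A2 becomes the C2 aryl. On reliability of the individual steps this plan is at least as strong as the chosen one, and it needs no regiochemical decision on a phenol.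
- Against: A1 must first be made enantiopure over several steps from 3, and the key step itself creates no difficult centre. The sensitive cis benzylic centre is formed last, in a Lewis acid medium next to a para-alkoxyaryl group, where it is most easily epimerised. The sequence is longer by about three steps.
- In its place the chosen strategy offers a catalytic two-aldehyde entry that sets the cis pair at the outset, and an end-game whose last centre is the thermodynamically favoured one.

Alternative 2: The C2–C3 bond is cut. In α-diazo ester A3 the future O1 links the C5 carbinol carbon to a 4-benzyloxy-3,5-dimethoxybenzyl group. Rh2(OPiv)4 would generate the carbene at C3, which inserts into the ether-activated benzylic C–H bond five atoms away and closes the ring to ester A4, with the ester where the C3 methyl of 13 stands.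
- For: a C–C bond and the ring form in one step at a site favoured electronically and geometrically. Both aryl-bearing carbons already carry their oxygen, so no Lewis acid arylation is needed; on that point it is stronger than the chosen route.
- Against: the C4/C5 relationship must already exist in A3, so the key step does not address the hard pair. The carbene has a C4–H beside it, so a 1,2-hydride shift to the carbene carbon competes, as do insertion into the OCH2Ph groups and attack on the electron-rich arenes. Two new centres (C2 and C3) must emerge 2,3-trans and 2,5-cis from one transition state. The ester of A4 must then be taken down to a methyl group by reduction, activation and hydride displacement at a hindered carbon.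
- The chosen route keeps every carbon at its final oxidation level after step 4 and is shorter by four to five steps.

Alternative 3: The bonds O1–C5 and C4–C5 are cut. The (Z)-anti enol carbamate A5, the product of a carbamate-directed homoaldol addition to 3, would condense through its hydroxyl group with a second molecule of 3 under BF3·OEt2. The enol carbamate carbon attacks the resulting oxocarbenium ion, and ring closure gives the tetrahydrofuran A6, which carries a formyl group where 13 has its C4 methyl.
- For: the plan is convergent, and the C2/C3 trans relationship is fixed in A5 before the ring closes. The homoaldol step under a stoichiometric chiral diamine is a firmer basis for absolute configuration than the carbene annulation of the chosen route; on enantiocontrol this alternative is stronger.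
- Against: the cyclisation to A6 must place the C5 aryl cis to the C4 substituent, and that substituent is a formyl group on an epimerisable centre, so the hard pair is formed with uncertain control and left labile. The formyl group of A6 must be reduced to methyl in two or three steps that spare two benzylic ethers. A stoichiometric chiral amine and a metal exchange are required to reach A5.
- The chosen strategy offers a catalytic source of chirality, carries the C4 methyl from the start, and is shorter.

Key step: step 2

Remark: the sense of asymmetric induction of the triazolium catalyst on this aldehyde/enal pair is not asserted; a first run shows which enantiomer of the catalyst gives lactone 5, and the rest of the route is the same either way.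

## Route

Step 1
Reactants: 1 syringaldehyde; 2 benzyl bromide
Product: 3 4-(benzyloxy)-3,5-dimethoxybenzaldehyde
Conditions: K2CO3, DMF, 60 °C
Reagents that add atoms: none
Why: Williamson ether synthesis; the phenoxide formed with K2CO3 displaces bromide from 2 (SN2), and the aldehyde is untouched.

Step 2
Reactants: 3 4-(benzyloxy)-3,5-dimethoxybenzaldehyde; 4 (E)-but-2-enal
Product: 5 (4S,5R)-5-[4-(benzyloxy)-3,5-dimethoxyphenyl]-4-methyldihydrofuran-2(3H)-one
Conditions: cis-2-mesityl-5a,10b-dihydro-4H,6H-indeno[2,1-b][1,2,4]triazolo[4,3-d][1,4]oxazin-2-ium chloride (15 mol %, the enantiomer that delivers the 4S,5R lactone), DBU (15 mol %), THF, 4 Å MS, 25 °C; 4 (2.5 equiv) added over 12 h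
Reagents that add atoms: none
Why: DBU liberates the triazolylidene, which adds to the formyl carbon of 4; proton transfer gives the Breslow intermediate, a conjugated enaminol whose β-carbon (the future C4) is nucleophilic. This carbon adds to the carbonyl carbon of 3 (the future C5), the resulting enol tautomerises to an acyl triazolium, and the C5 alkoxide acylates it, which forms O1–C2 and releases the carbene. The closest known reaction type is the carbene-catalysed homoenolate annulation of enals with aryl aldehydes to cis-γ-butyrolactones. The single ring is closed by a 5-exo-trig attack of the alkoxide oxygen on the acyl carbon. C5 is controlled by the catalyst: the fused indane shields one face of the extended enaminol, so 3 is met from the open face with one of its own faces turned to the nucleophile; C4 is set in the same bond formation, in a compact transition state (enol O–H hydrogen-bonded to the aldehyde oxygen) that places the aryl group and the β-methyl group cis. The step needs cross- rather than self-annulation of 4, which the slow addition of 4 to 3 secures by keeping the enal the scarcer electrophile; it needs homoenolate rather than acyl-anion chemistry of 3, for which an N-mesityl triazolium is the established choice; and it needs an electrophilic aldehyde, which 3 is because it cannot enolise and its para oxygen, flanked by two methoxy groups, is twisted out of conjugation with the carbonyl group.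

Step 3
Reactants: 5 (4S,5R)-5-[4-(benzyloxy)-3,5-dimethoxyphenyl]-4-methyldihydrofuran-2(3H)-one
Product: 7 (3S,4S,5R)-5-[4-(benzyloxy)-3,5-dimethoxyphenyl]-3,4-dimethyldihydrofuran-2(3H)-one, via lithium enolate 6 (not isolated)
Conditions: LiN(SiMe3)2, THF, −78 °C; MeI, −78 → −40 °C
Reagents that add atoms: iodomethane, CI
Why: Alkylation of a lactone lithium enolate. The C4 methyl and the C5 aryl group lie on the same face of planar enolate 6, so iodomethane enters from the other face and the new C3 methyl is trans to the C4 methyl (S at C3); this is also the more stable epimer.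

Step 4
Reactants: 7 (3S,4S,5R)-5-[4-(benzyloxy)-3,5-dimethoxyphenyl]-3,4-dimethyldihydrofuran-2(3H)-one
Product: 9 (3S,4S,5R)-5-[4-(benzyloxy)-3,5-dimethoxyphenyl]-3,4-dimethyltetrahydrofuran-2-yl acetate (mixture of C2 epimers), via aluminium hemiacetal 8 (not isolated)
Conditions: i-Bu2AlH, CH2Cl2, −78 °C; then pyridine, DMAP, Ac2O, −78 → 0 °C
Reagents that add atoms: acetic anhydride, CC(=O)OC(C)=O
Why: One-pot reductive acetylation of a lactone; i-Bu2AlH adds once at −78 °C and the stable aluminium hemiacetal 8 is acetylated in the flask, so no hydroxy aldehyde is set free and C3 cannot epimerise. The acetal centre forms as a mixture, which does not matter because C2 becomes planar in step 5.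

Step 5
Reactants: 9 (3S,4S,5R)-5-[4-(benzyloxy)-3,5-dimethoxyphenyl]-3,4-dimethyltetrahydrofuran-2-yl acetate; 10 2,6-dimethoxyphenol
Product: 12 4-{(2S,3S,4S,5R)-5-[4-(benzyloxy)-3,5-dimethoxyphenyl]-3,4-dimethyltetrahydrofuran-2-yl}-2,6-dimethoxyphenol, via oxocarbenium ion 11 (not isolated)
Conditions: 10 (3 equiv), BF3·OEt2, CH2Cl2, −78 → −40 °C
Reagents that add atoms: none
Why: BF3·OEt2 ionises the anomeric acetate to oxocarbenium ion 11, which is captured by C4 of phenol 10 (para to the hydroxyl, both ortho positions being blocked) in a Friedel–Crafts C-arylation. The arene approaches C2 anti to the adjacent C3 methyl group, and this 2,3-trans arrangement is also the more stable one, to which the centre can settle because the C2–O1 bond of a 4-hydroxyaryl product and the C2–OAr bond of any O-arylated acetal re-ionise under BF3·OEt2. C5 is left alone at this temperature because its aryl group, with the para oxygen benzylated and twisted out of conjugation, stabilises a benzylic cation far less.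

Step 6
Reactants: 12 4-{(2S,3S,4S,5R)-5-[4-(benzyloxy)-3,5-dimethoxyphenyl]-3,4-dimethyltetrahydrofuran-2-yl}-2,6-dimethoxyphenol
Product: 13 4,4'-[(2S,3S,4S,5R)-3,4-dimethyltetrahydrofuran-2,5-diyl]bis(2,6-dimethoxyphenol)
Conditions: H2 (1 atm), 10% Pd/C, EtOAc, 25 °C
Reagents that add atoms: none
Why: Hydrogenolysis of an aryl benzyl ether over palladium. The O–CH2Ph bond should be cleaved much faster than the two secondary benzylic C–O bonds of the ring in a neutral aprotic solvent at 1 atm, and no stereocentre is involved.

## Compound list

1 | syringaldehyde (4-hydroxy-3,5-dimethoxybenzaldehyde) | COc1cc(C=O)cc(OC)c1O | starting material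
2 | benzyl bromide | BrCc1ccccc1 | starting material
3 | 4-(benzyloxy)-3,5-dimethoxybenzaldehyde | COc1cc(C=O)cc(OC)c1OCc1ccccc1 | intermediate
4 | (E)-but-2-enal | C/C=C/C=O | starting material
5 | (4S,5R)-5-[4-(benzyloxy)-3,5-dimethoxyphenyl]-4-methyldihydrofuran-2(3H)-one | O=C1O[C@@H](c2cc(OC)c(OCc3ccccc3)c(OC)c2)[C@@H](C)C1 | intermediate
6 | lithium (4S,5R)-5-[4-(benzyloxy)-3,5-dimethoxyphenyl]-4-methyl-4,5-dihydrofuran-2-olate (lithium enolate of 5) | [Li]OC=1O[C@@H](c2cc(OC)c(OCc3ccccc3)c(OC)c2)[C@@H](C)C=1 | intermediate (not isolated)
7 | (3S,4S,5R)-5-[4-(benzyloxy)-3,5-dimethoxyphenyl]-3,4-dimethyldihydrofuran-2(3H)-one | O=C1O[C@@H](c2cc(OC)c(OCc3ccccc3)c(OC)c2)[C@@H](C)[C@@H]1C | intermediate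
8 | diisobutylaluminium (3S,4S,5R)-5-[4-(benzyloxy)-3,5-dimethoxyphenyl]-3,4-dimethyltetrahydrofuran-2-olate (aluminium hemiacetal, C2 epimers) | CC(C)C[Al](CC(C)C)OC1O[C@@H](c2cc(OC)c(OCc3ccccc3)c(OC)c2)[C@@H](C)[C@@H]1C | intermediate (not isolated)
9 | (3S,4S,5R)-5-[4-(benzyloxy)-3,5-dimethoxyphenyl]-3,4-dimethyltetrahydrofuran-2-yl acetate (C2 epimers) | CC(=O)OC1O[C@@H](c2cc(OC)c(OCc3ccccc3)c(OC)c2)[C@@H](C)[C@@H]1C | intermediate
10 | 2,6-dimethoxyphenol | COc1cccc(OC)c1O | starting material
11 | (3S,4S,5R)-5-[4-(benzyloxy)-3,5-dimethoxyphenyl]-3,4-dimethyl-4,5-dihydro-3H-furan-1-ium (oxocarbenium ion) | C1=[O+][C@@H](c2cc(OC)c(OCc3ccccc3)c(OC)c2)[C@@H](C)[C@@H]1C | intermediate (not isolated)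
12 | 4-{(2S,3S,4S,5R)-5-[4-(benzyloxy)-3,5-dimethoxyphenyl]-3,4-dimethyltetrahydrofuran-2-yl}-2,6-dimethoxyphenol | COc1cc([C@H]2O[C@@H](c3cc(OC)c(OCc4ccccc4)c(OC)c3)[C@@H](C)[C@@H]2C)cc(OC)c1O | intermediate
13 | 4,4'-[(2S,3S,4S,5R)-3,4-dimethyltetrahydrofuran-2,5-diyl]bis(2,6-dimethoxyphenol) | COc1cc([C@H]2O[C@@H](c3cc(OC)c(O)c(OC)c3)[C@@H](C)[C@@H]2C)cc(OC)c1O | target

## Step count and least certain steps

Total step count: 6. Longest linear sequence: 6 (1 → 3 → 5 → 7 → 9 → 12 → 13).

**Step 2 (key step).** The likely failure is loss of chemoselectivity and of stereocontrol, not failure to react.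
- The homoenolate may be protonated at its β-carbon, or add to a second molecule of 4, faster than it adds to 3.
- The enantiomeric purity may be only moderate. Chiral triazolium catalysts are best established for more activated carbonyl acceptors than simple aryl aldehydes, and a β-methyl enal gives the catalyst less to hold than a β-aryl enal.
- Some trans lactone is to be expected and removed.

The enantiomeric purity of 5 would be measured at this stage and, if needed, raised by crystallisation of 5 or 7. A Lewis acid co-catalyst such as Ti(Oi-Pr)4 or LiCl is the first variation of conditions.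

Fallback, setting out from 3 and coming back at 5: the pair is made by a stoichiometric crotyl transfer instead. Aldehyde 3 is treated at −78 °C with the (Z)-crotyl reagent generated in the flask from cis-but-2-ene, n-BuLi/KOt-Bu, B-methoxydiisopinocampheylborane and BF3·OEt2. The antipode of the borane is the one that gives the 1R,2S product, expected to be the one derived from (−)-α-pinene. Work-up with NaOH/H2O2 gives (1R,2S)-1-[4-(benzyloxy)-3,5-dimethoxyphenyl]-2-methylbut-3-en-1-ol F1; the closed chair transition state of a (Z)-crotylborane gives the syn alcohol, which maps onto the cis lactone. Hydroboration of the vinyl group with 9-borabicyclo[3.3.1]nonane and oxidation gives (1R,2S)-1-[4-(benzyloxy)-3,5-dimethoxyphenyl]-2-methylbutane-1,4-diol F2. TEMPO with PhI(OAc)2 oxidises the primary alcohol of F2, and the oxidation runs on, through ring closure at the aldehyde stage, to lactone 5.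

**Step 5.** Three processes may interfere.
- Attack of the electrophile at C3 of phenol 10, which is ortho and para to the two methoxy groups, instead of C4, or persistence of O-arylation.
- Entry of the arene on the face of C2 that is cis to the C3 methyl. The face anti to the C3 methyl also carries the C4 methyl and the C5 aryl group, so the kinetic preference may be weak. Correction then depends on re-ionisation at C2.
- Ionisation at C5 on prolonged exposure or warming, which would erase the cis relationship.

Fallback, setting out from 7 and coming back at 12: the C2–O1 bond is closed last instead of the C2–aryl bond.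
- Lactone 7 is reduced with i-Bu2AlH at −78 °C and worked up to the lactol (3S,4S,5R)-5-[4-(benzyloxy)-3,5-dimethoxyphenyl]-3,4-dimethyltetrahydrofuran-2-ol F3.
- Commercial 4-bromo-2,6-dimethoxyphenol is silylated (t-BuMe2SiCl, imidazole) to (4-bromo-2,6-dimethoxyphenoxy)(tert-butyl)dimethylsilane F4 and converted with Mg into [4-(tert-butyldimethylsilyloxy)-3,5-dimethoxyphenyl]magnesium bromide F5.
- F5 adds to the open hydroxy aldehyde form of F3, after deprotonation with i-PrMgCl, to give (1R,2S,3S)-1-[4-(benzyloxy)-3,5-dimethoxyphenyl]-4-[4-(tert-butyldimethylsilyloxy)-3,5-dimethoxyphenyl]-2,3-dimethylbutane-1,4-diol F6 as a mixture at C4.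
- Bu4NF frees the phenol to give (1R,2S,3S)-1-[4-(benzyloxy)-3,5-dimethoxyphenyl]-4-(4-hydroxy-3,5-dimethoxyphenyl)-2,3-dimethylbutane-1,4-diol F7.
- A trace of acid (pyridinium p-toluenesulfonate, CH2Cl2) ionises the benzylic alcohol of F7 that stands para to the free phenol (quinone-methide-type activation), and the C1 hydroxyl closes the ring at that carbon (5-exo-trig) to give 12.

The regiochemistry of the arene is fixed by the bromide. The new centre closes to the more stable 2,3-trans arrangement whatever the configuration of the carbinol. C5 should keep its configuration because its C–O bond is not broken; only the benzylic alcohol next to the free phenol ionises under these conditions.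

**Step 6.** The likely failure is reductive cleavage of a ring C–O bond, both of which are benzylic, in competition with debenzylation, which would open the ring.

Fallback, setting out from 1 and coming back at 13: the protecting group is changed to one that leaves without hydrogen.
- Syringaldehyde 1 is alkylated with allyl bromide (K2CO3, DMF) to 4-(allyloxy)-3,5-dimethoxybenzaldehyde F8.
- F8 is carried through the conditions of steps 2 to 5: annulation with 4 to (4S,5R)-5-[4-(allyloxy)-3,5-dimethoxyphenyl]-4-methyldihydrofuran-2(3H)-one F9, methylation to (3S,4S,5R)-5-[4-(allyloxy)-3,5-dimethoxyphenyl]-3,4-dimethyldihydrofuran-2(3H)-one F10, reductive acetylation to (3S,4S,5R)-5-[4-(allyloxy)-3,5-dimethoxyphenyl]-3,4-dimethyltetrahydrofuran-2-yl acetate F11, and arylation with 10 to 4-{(2S,3S,4S,5R)-5-[4-(allyloxy)-3,5-dimethoxyphenyl]-3,4-dimethyltetrahydrofuran-2-yl}-2,6-dimethoxyphenol F12.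
- The allyl group is then transferred to morpholine with Pd(PPh3)4 (zerovalent palladium) in THF at room temperature, which gives 13 without exposing the ring to hydrogen or acid.

The allyl ether should be inert to the carbene, the amide base, the aluminium hydride and BF3·OEt2 at low temperature, and an aromatic Claisen shift is blocked at both ortho positions.

## Further compounds

F1 | step 2 | (1R,2S)-1-[4-(benzyloxy)-3,5-dimethoxyphenyl]-2-methylbut-3-en-1-ol | O[C@@H](c1cc(OC)c(OCc2ccccc2)c(OC)c1)[C@@H](C)C=C
F2 | step 2 | (1R,2S)-1-[4-(benzyloxy)-3,5-dimethoxyphenyl]-2-methylbutane-1,4-diol | O[C@@H](c1cc(OC)c(OCc2ccccc2)c(OC)c1)[C@@H](C)CCO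
F3 | step 5 | (3S,4S,5R)-5-[4-(benzyloxy)-3,5-dimethoxyphenyl]-3,4-dimethyltetrahydrofuran-2-ol (C2 epimers) | OC1O[C@@H](c2cc(OC)c(OCc3ccccc3)c(OC)c2)[C@@H](C)[C@@H]1C
F4 | step 5 | (4-bromo-2,6-dimethoxyphenoxy)(tert-butyl)dimethylsilane | COc1cc(Br)cc(OC)c1O[Si](C)(C)C(C)(C)C
F5 | step 5 | [4-(tert-butyldimethylsilyloxy)-3,5-dimethoxyphenyl]magnesium bromide | COc1cc([Mg]Br)cc(OC)c1O[Si](C)(C)C(C)(C)C
F6 | step 5 | (1R,2S,3S)-1-[4-(benzyloxy)-3,5-dimethoxyphenyl]-4-[4-(tert-butyldimethylsilyloxy)-3,5-dimethoxyphenyl]-2,3-dimethylbutane-1,4-diol (C4 epimers) | O[C@@H](c1cc(OC)c(OCc2ccccc2)c(OC)c1)[C@@H](C)[C@@H](C(O)c1cc(OC)c(O[Si](C)(C)C(C)(C)C)c(OC)c1)C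
F7 | step 5 | (1R,2S,3S)-1-[4-(benzyloxy)-3,5-dimethoxyphenyl]-4-(4-hydroxy-3,5-dimethoxyphenyl)-2,3-dimethylbutane-1,4-diol (C4 epimers) | O[C@@H](c1cc(OC)c(OCc2ccccc2)c(OC)c1)[C@@H](C)[C@@H](C(O)c1cc(OC)c(O)c(OC)c1)C
F8 | step 6 | 4-(allyloxy)-3,5-dimethoxybenzaldehyde | COc1cc(C=O)cc(OC)c1OCC=C
F9 | step 6 | (4S,5R)-5-[4-(allyloxy)-3,5-dimethoxyphenyl]-4-methyldihydrofuran-2(3H)-one | O=C1O[C@@H](c2cc(OC)c(OCC=C)c(OC)c2)[C@@H](C)C1
F10 | step 6 | (3S,4S,5R)-5-[4-(allyloxy)-3,5-dimethoxyphenyl]-3,4-dimethyldihydrofuran-2(3H)-one | O=C1O[C@@H](c2cc(OC)c(OCC=C)c(OC)c2)[C@@H](C)[C@@H]1C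
F11 | step 6 | (3S,4S,5R)-5-[4-(allyloxy)-3,5-dimethoxyphenyl]-3,4-dimethyltetrahydrofuran-2-yl acetate (C2 epimers) | CC(=O)OC1O[C@@H](c2cc(OC)c(OCC=C)c(OC)c2)[C@@H](C)[C@@H]1C
F12 | step 6 | 4-{(2S,3S,4S,5R)-5-[4-(allyloxy)-3,5-dimethoxyphenyl]-3,4-dimethyltetrahydrofuran-2-yl}-2,6-dimethoxyphenol | COc1cc([C@H]2O[C@@H](c3cc(OC)c(OCC=C)c(OC)c3)[C@@H](C)[C@@H]2C)cc(OC)c1O
A1 | alternative 1 | (S)-5-[4-(benzyloxy)-3,5-dimethoxyphenyl]furan-2(5H)-one | COc1cc([C@H]2OC(=O)C=C2)cc(OC)c1OCc1ccccc1
A2 | alternative 1 | (3S,4S,5S)-5-[4-(benzyloxy)-3,5-dimethoxyphenyl]-3,4-dimethyldihydrofuran-2(3H)-one | COc1cc([C@H]2OC(=O)[C@@H](C)[C@@H]2C)cc(OC)c1OCc1ccccc1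
A3 | alternative 2 | methyl (3S,4R)-4-[4-(benzyloxy)-3,5-dimethoxyphenyl]-4-{[4-(benzyloxy)-3,5-dimethoxybenzyl]oxy}-2-diazo-3-methylbutanoate | COc1cc(CO[C@@H](c2cc(OC)c(OCc3ccccc3)c(OC)c2)[C@@H](C)C(=[N+]=[N-])C(=O)OC)cc(OC)c1OCc1ccccc1
A4 | alternative 2 | methyl (2S,3S,4S,5R)-2,5-bis[4-(benzyloxy)-3,5-dimethoxyphenyl]-4-methyltetrahydrofuran-3-carboxylate | COc1cc([C@H]2O[C@@H](c3cc(OC)c(OCc4ccccc4)c(OC)c3)[C@@H](C)[C@@H]2C(=O)OC)cc(OC)c1OCc1ccccc1
A5 | alternative 3 | (1Z,3S,4S)-4-[4-(benzyloxy)-3,5-dimethoxyphenyl]-4-hydroxy-3-methylbut-1-en-1-yl diisopropylcarbamate | COc1cc([C@@H](O)[C@@H](C)/C=C\OC(=O)N(C(C)C)C(C)C)cc(OC)c1OCc1ccccc1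
A6 | alternative 3 | (2R,3S,4S,5S)-2,5-bis[4-(benzyloxy)-3,5-dimethoxyphenyl]-4-methyltetrahydrofuran-3-carbaldehyde (formyl on C4 in the numbering of 13) | COc1cc([C@H]2O[C@@H](c3cc(OC)c(OCc4ccccc4)c(OC)c3)[C@@H](C=O)[C@@H]2C)cc(OC)c1OCc1ccccc1
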